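(The earlier runs and the new flask were computed for substances that don't exist, noise included.)

Time is one of the two numbers we need: the flask is read at 3.0 d. The other is the substrate lifetime τ, the mean wait of a substrate molecule before it becomes product. Catalyst, added ligand and held gas are alike in all runs. If that wait ignores the charge, the loss is pseudo-first-order, and a molecule reaches the reading unchanged with chance exp(−t/τ).

| flask | substrate | gas phase | catalyst | added ligand | remark | time |
|---|---|---|---|---|---|---|
| blue | 0.070 M | 5.6 mM (held) | 46 µM | 0.11 mM | run made earlier |  |
| red | 0.11 M | 5.6 mM (held) | 46 µM | 0.11 mM | run made earlier |  |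
| flask | 0.050 M | 5.6 mM (held) | 46 µM | 0.11 mM |  | 3.0 d |

- blue (time / d: product / %, idle complex B / %, substrate / %): 0.417: 13.8, 0, 83.7; 1.04: 32.7, 0, 66.3; 2.08: 55.5, 0.7, 43.0; 3.00: 70.3, 0, 32.4
- red (time / d: product / %, idle complex B / %, substrate / %): 0.833: 25.3, 2.5, 74.9; 1.67: 46.2, 0.9, 53.0; 2.50: 59.9, 0.2, 40.7; 3.00: 67.2, 0.7, 33.9

(scatter of a reading: 1 percentage point)

1. how much product and idle complex B together there is at 3.0 d, in percent of the substrate charged
2. concentration of dissolved gas in solution at 3.0 d, in percent of saturation

- for product the idle complex B is counted in
- at the start none of the gas phase is in solution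

Blue and red differ in charge, yet after 3.00 d they read 70.3% and 67.2% of it, so we take the wait as the same at both charges and assume it for the flask, reading no sign of a gas shortage. Each fraction gives a lifetime, and their mean is τ = 2.58 d. The reading lies 1.16 lifetimes out, so we expect a converted fraction of 68.7%. The forecast, calling the reaction “essentially first order in substrate”, gives 69% and 98%; on product we agree.

The flask gives 71.1% of product and idle complex B together, 2.4 percentage points above our τ reckoning, and dissolved gas at 99.8% of saturation.

    substrate + dissolved gas + catalyst → catalyst + product (k = 4600 /M²/min)
    gas phase ⇌ dissolved gas, rate k2*(csat - [dissolved gas]) (kL = 0.310 /min)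
    substrate + catalyst ⇌ idle complex A, settled at all times (K = 6.80 /M)
    catalyst + added ligand ⇌ idle complex C, settled at all times (K = 35000 /M)
    catalyst + product ⇌ idle complex B, settled at all times (K = 6.80 /M)

A lower charge of added ligand is what would make the forecast's 69% wrong, as a neighbour flask shows. The binding of catalyst and added ligand into idle complex C is a part of the reason, together with the early reading, that this flask stands at 71.1%, against 97.7% without that binding and >99.9% at 30.0 d. At the reading, the neighbour flask with 2.8 × 10⁻⁵ M of added ligand has 53.6% of its catalyst free, against 24.4% in this flask. The first equation's rate goes with free catalyst, so we shorten τ by that ratio to 1.17 d, which gives a converted fraction of 92.3%; that neighbour flask gives 93.4%.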